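The rate constants are invented.

I must choose the temperature for making Wu, so I reckon how much Wu can stand against the dissolved Gu that destroys it.

| flask | Jo | temperature | time |
|---|---|---|---|
| cedar | 0.50 M | 100 °C | 2.5 min |
| ash | 0.50 M | 80 °C | 2.5 min |

    Gu ⇌ Xi (K1 = 0.66, k1 = 0.018 s⁻¹, Ea1 = 105 kJ mol⁻¹, ΔH1 = −2.00 kJ mol⁻¹)
    Xi ⇌ Qe (K2 = 0.83, k2 = 0.054 s⁻¹, Ea2 = 82.0 kJ mol⁻¹, ΔH2 = −51.0 kJ mol⁻¹)
    Xi → Ez (k3 = 0.068 s⁻¹, Ea3 = 106 kJ mol⁻¹)
    Ez → Ek (k4 = 0.028 s⁻¹, Ea4 = 96.0 kJ mol⁻¹)
    Ek → Wu (k5 = 0.0062 s⁻¹, Ea5 = 104 kJ mol⁻¹)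
    Jo ⇌ Gu, rate k6*(cs6 - [Gu]) while solid is left; crystals form when [Gu] > cs6 (cs6 = 0.36 M, k6 = 0.011 s⁻¹)
    Gu + Wu → Jy (k7 = 0.31 L mol⁻¹ s⁻¹, Ea7 = 50.0 kJ mol⁻¹)
    (constants at 80 °C)

- in percentages every species weighs as the Jo in it: one Jy counts as two
- as a solid, counted per litre of solution: Jo
- the list of constants is for 80 °C, to be carried to other temperatures by the activation energies and enthalpies
- at the start none of Jo is in solution
- what has only dissolved of Jo counts as not reacted

- the flask that comes out highest in amount of Wu, in percent of the Jo charged, or "all alike" when all lie within 1.5 percentage points (cedar / ash / all alike)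
- Wu at the end, in percent of the Jo charged, cedar
- Wu at the end, in percent of the Jo charged, ash

I replace the Gu curve by one level G, a quasi-steady state while solid lasts, where dissolving balances the forward step Gu → Xi. With dissolution coefficient k_d, solubility c_s and forward constant k_f, and with the return from Xi neglected, G = k_d·c_s/(k_d + k_f).

In ash this gives 0.137 M. In cedar k_f grows to 0.122 s⁻¹, while k_d carries no activation energy, so G falls to 0.0297 M.

Wu is made from Ek with constant k_m and lost to Gu with constant k_x. In ash the holding ratio φ, the Wu standing per Ek where making equals loss, k_m/(k_x·G), is 0.146. In cedar it is 1.80. I choose cedar because its φ stands far above that of ash, but my reckoning gives no percentage of Wu.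

The forecast puts cedar first, at 22% against 1.7% for ash, saying “the higher Gu consumes that Wu quickly”.

The simulation gives 24.9% Wu in cedar and 2.00% in ash, so cedar comes out higher. My levels G are 27.3% of the charge in ash and 5.94% in cedar, and at half time Gu stands at 26.5% in ash and 5.54% in cedar. At half time, with Jo still standing as solid at 54.7% in ash and 45.6% in cedar, Wu per Ek is 0.0761 in ash, below 0.146, and 1.08 in cedar, below 1.80. So at that moment each flask stands under its φ, and cedar stands above ash, in the order φ gave.

In ash, Jo was still dissolving at 2.50 min, with 19.2% left as solid and Gu at 29.7%, while Ek had reached 19.3% and Jy 7.83%. In cedar, the dissolving of Jo passed the midpoint of its turnover at 1.15 min, and by 2.50 min Jo stood at 0%, Gu had fallen to 0.507%, and Jy had risen from 18.1% to 64.4%.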